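## The problem

Compound 21 is a trans-fused hydroazulene; in guaiane numbering the five-membered ring is C1–C2–C3–C4–C5 and the seven-membered ring C1–C10–C9–C8–C7–C6–C5, with the C15 methyl on C4, the C14 methyl on C10 and the isopropyl group on C7. With β defined as the face that carries the isopropyl group, the seven stereocentres (1R,3R,4S,5S,7R,8R,10S) are H1 α and H5 β at the ring fusion, the C8 veratrate and the C10 hydroxyl β, and the C3–C4 epoxide oxygen α. Only the vicinal cis pair C7/C8 has to be set in the absolute sense; once in place, its two β substituents can shield one face of the seven-membered ring and so govern C5 (1,3 to C7) and C10 (1,3 to C8). C1 is α to C10 and can be corrected by equilibration for as long as C10 is a carbonyl group, but not afterwards. The epoxide has no hydroxyl on its own face to direct it, so its configuration must come from the shape of the cyclopentene that the trans fusion locks. The trisubstituted epoxide and the tertiary alcohol do not tolerate acid (opening, transannular ether formation, dehydration), the aryl ester does not tolerate hydride or organometallic reagents, and every C10 ketone on the way has the C8 oxygen in the β-position and can lose it by E1cB elimination; the ester and the epoxide therefore belong at the end. The feature that opens the synthesis is the parent alkene of the epoxide: its substituted carbon C4 is bonded to the fusion carbon C5 and its neighbour C2 is bonded to C1, so that with C10 as a ketone the C1–C5 bond is the alkene of a cyclohept-2-enone and C2–C3–C4–C15 is the chain of a buta-2,3-dienoate with C15 as the ester carbon. A nucleophilic phosphine can join these two pieces in a [3+2] annulation that forms C4–C5 and C1–C2 and leaves the alkene exactly at C3=C4.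

## Retrosynthesis

**Epoxide (21 ⇒ 20).** The C3–O and C4–O bonds are cut first. The epoxide is the most acid-sensitive group, and made last it has to survive no further step; epoxidation before the ester is attached would expose it to alkoxides during desilylation and to acylation. Alkene 20 holds five of the seven stereocentres. The forward step must deliver oxygen to the α face of C3=C4 without a directing group.

**Ester and silyl ether (20 ⇒ 18 + 19; 18 ⇒ 17).** Cutting the acyl–oxygen bond at C8 gives diol 18 and acid chloride 19. The veratrate cannot be carried earlier because hydride and organometallic steps precede it. Diol 18 comes from silyl ether 17. The acylation has to choose the secondary over the tertiary alcohol, which sterics should ensure.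

**C15 (17 ⇒ 15 ⇒ 14).** The C4 methyl is traced to a hydroxymethyl group (15) and that to an ethyl ester (14); two C–O bonds are exchanged for C–H. The ester is the activating group that the three-carbon partner of the annulation needs, and no comparable annulation exists for a methyl-bearing partner, so these two reductive steps are the price of the key step. Forward, the ester must be reduced 1,2 and the allylic oxygen replaced by hydrogen without moving the alkene.

**C14 (14 ⇒ 13).** Cutting the C10–C14 bond gives ketone 13. The ketone cannot be methylated earlier, because it activates the enone for the annulation and makes C1 epimerisable; it must be methylated before the ester reduction, which would otherwise reduce it. Forward, methyl must reach the α face of C10 and react with the ketone, not the ester.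

**Annulation (13 ⇒ 12 ⇒ 10 + 11).** C4–C5 and C1–C2 are cut together: 13 goes back to its C1 epimer 12 and then to enone 10 and allenoate 11. Against single-bond cuts at C1–C5 or C1–C10 (next section), this pair removes a ring, two stereocentres and four carbons in one catalytic step. What remains is a monocyclic enone with two stereocentres. Forward, a reluctant cyclic enone must react, C4 (not C2) must bond to C5 from the α face, and the C1 equilibrium must favour the trans fusion.

**Enone (10 ⇒ 9 ⇒ 8).** Enone 10 is the conjugated isomer of the β,γ-unsaturated ketone 9, which is the ketone of ketal 8. No C–C bond is cut; the alkene is moved from C1=C5 to C5=C6 because that is where the ring opening below leaves it. Forward, the ketal must be hydrolysed without loss of the silyl ether and the alkene conjugated without β-elimination.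

**Desymmetrisation (8 ⇒ 7 ⇒ 5 + 6).** After removal of the silyl group, cutting the C7–isopropyl bond and rejoining the C8 oxygen to C5 gives the meso oxabicyclic ketal 5 and diisopropylzinc 6. One catalytic step then sets C7 and C8 together, cis, in the absolute sense. An acyclic route (auxiliary alkylation, aldol addition, ring-closing metathesis) would reach 10 by more certain single steps but needs about three steps more. Forward, a secondary alkyl group must be transferred syn to the bridge oxygen with high enantioselectivity.

**(4+3) Cycloaddition (5 ⇒ 4 ⇒ 1 + 2).** Ketal 5 comes from ketone 4, whose two C–C bonds between the furan α-carbons and the acetone termini are cut to give furan 1 and tetrabromoacetone 2. The forward reaction is a standard reductive oxyallyl cycloaddition and sets no stereochemistry, since 4 is meso.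

## Roads not taken

**Alternative 1:** The cut runs through C1–C5 and C5–C6: C5 is taken out as a carbene carbon and the seven-membered ring is traced back to a benzene ring. Forward, the aryl diazoketone A1, whose tetrasubstituted arene already carries the C14 methyl, the isopropyl group and the C8 oxygen as a methyl ether, would be decomposed by a chiral dirhodium tetracarboxylate (divalent rhodium) or a monovalent copper bisoxazoline complex. Intramolecular Buchner reaction (cyclopropanation of the C1–C6 arene bond, then electrocyclic opening of the norcaradiene) gives the dihydroazulenone A2.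
- Merits: the whole skeleton except C15 arises in very few steps from a cheap arene; C15 then enters by methyl addition to the C4 ketone, and dehydration of that carbinol could give the C3=C4 alkene directly.
- Weak points: A2 holds one stereocentre (C5) on a flat trienyl ether. C1, C7, C8 and C10 would each have to be set by face-selective reduction, hydration or protonation of a cycloheptatriene with only C5 to steer them, and the trans fusion must be made from an sp2 C1. Such azulenones also isomerise readily to tetralones in acid.
- Comparison: in steps to the bicyclic skeleton this road is clearly shorter than the chosen one, and it needs no thermodynamic gamble at C1 when the rings form. The chosen plan sets C7 and C8 first by a catalyst and then lets them control C5 and C10, so every stereocentre has a named source; Alternative 1 has its hardest stereochemical work still ahead once the rings are closed.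

**Alternative 2:** The cut is the C1–C5 bond alone, which turns the bicycle into a ten-membered ring. Forward, mild acid would open the 4,5-epoxide of the germacrenyl veratrate A3, the C1=C10 alkene would attack C5 across the ring, and the C10 cation would be captured by the carbonyl oxygen of the C8 ester and released by water to give the diol ester A4.
- Merits: one step closes both rings and sets C1, C4, C5 and C10; participation of the ester guarantees the cis relation of the C8 and C10 oxygens; the veratrate is carried from the start, so no protecting group is needed.
- Weak points: the enantiopure (E)-cyclodecene A3, with four stereocentres, a regioselective 4,5-epoxidation and a conformationally labile ring, is itself a long synthesis. A4 carries a C4 carbinol and not the epoxide, so regioselective dehydration of one of two tertiary alcohols toward C3 (not toward C15 or C5) and an α-epoxidation still follow. Hydrolysis of the cyclic acyloxonium stage can also leave the acyl group on the C10 oxygen.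
- Comparison: in stereocentres set per step and in economy of protecting groups this road is better than the chosen one, and its control of C10 by neighbouring-group participation is more certain than face selection in an organometallic addition. The chosen plan answers with starting materials a few steps away instead of a medium ring, and with an alkene that the annulation mechanism places at C3=C4 without a regiochemical choice.

**Alternative 3:** The cut is C1–C10, so the seven-membered ring is closed last onto a preformed cyclopentenone. Forward, a triazolium-derived carbene would turn the C10 aldehyde of A5 into an acyl anion equivalent that adds to the enone β-carbon C1 (intramolecular Stetter reaction) and gives the dione A6.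
- Merits: C15 is a methyl group from the start, which saves the ester reduction and deoxygenation of the chosen plan; the C3 ketone is a direct handle for the C3=C4 alkene (enol triflate toward C4, then reduction); C1 lies α to C10 and can be equilibrated as in the chosen plan.
- Weak points: Stetter closures are reliable for five- and six-membered rings and rare for seven. The aldehyde of A5 has the C8 silyloxy group in the β-position and is prone to elimination under the basic carbene conditions. A5 needs a trans-4,5-disubstituted cyclopentenone with an epimerisable centre joined to the C7/C8 unit, and the two ketones of A6 must be told apart before C10 is methylated.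
- Comparison: Alternative 3 is better on the oxidation state of C15 and equal on the C1 question. The chosen plan forms the easy five-membered ring on an existing seven-membered ring instead of the reverse, by a reaction whose regiochemistry is known for enones, and it carries a single ketone.

Key step: step 6

Assumption: the sense of asymmetric induction of the palladium–Tol-BINAP catalyst on ketal 5 is taken to be that which gives 7 with the (S)-ligand; if it is the opposite, the (R)-ligand is used and nothing else changes.

## Route

Step 1
Reactants: 1 furan; 2 1,1,3,3-tetrabromoacetone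
Product: 4 8-oxabicyclo[3.2.1]oct-6-en-3-one (meso), via dibromo cycloadduct 3 (not isolated)
Conditions: Zn, B(OEt)3, THF, rt; then Zn–Cu couple, NH4Cl, MeOH, −78 °C to rt
Reagents that add atoms: none
Why: Reductive (4+3) cycloaddition: zinc turns 2 into a 1,3-dibromo-2-oxyallyl species that adds across the 2,5-positions of furan, and the Zn–Cu couple then removes both α-bromines. The product is meso, so no stereochemistry has to be controlled.

Step 2
Reactants: 4 8-oxabicyclo[3.2.1]oct-6-en-3-one
Product: 5 spiro[1,3-dioxolane-2,3'-[8]oxabicyclo[3.2.1]oct[6]ene] (ethylene ketal of 4, meso)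
Conditions: HOCH2CH2OH, p-TsOH (cat.), benzene, reflux, Dean–Stark
Reagents that add atoms: ethylene glycol, OCCO
Why: Acid-catalysed ketalisation with azeotropic removal of water; the ketal keeps the future C10 carbonyl away from the organozinc reagent and from the zinc alkoxide formed in step 3.

Step 3
Reactants: 5 ethylene ketal of 8-oxabicyclo[3.2.1]oct-6-en-3-one; 6 diisopropylzinc
Product: 7 (7R,8S)-8-isopropyl-1,4-dioxaspiro[4.6]undec-9-en-7-ol (isopropyl and hydroxyl cis)
Conditions: Pd(CH3CN)2Cl2 (5 mol %), (S)-Tol-BINAP (5 mol %), Zn(OTf)2 (10 mol %), ClCH2CH2Cl, 60 °C; then aq. NH4Cl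
Reagents that add atoms: none
Why: Palladium-catalysed enantioselective alkylative ring opening of a meso oxabicyclic alkene with a dialkylzinc, known for dimethyl- and diethylzinc on oxabicyclo[3.2.1]octenes. A cationic alkylpalladium species (divalent palladium) adds isopropyl and palladium to the exo face and syn β-oxygen elimination opens the bridge, so isopropyl and hydroxyl are cis. The bisphosphine selects one of the two enantiotopic alkene carbons and so sets C7 and C8 (guaiane numbering) in one event.

Step 4
Reactants: 7 (7R,8S)-8-isopropyl-1,4-dioxaspiro[4.6]undec-9-en-7-ol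
Product: 8 tert-butyl{[(7R,8S)-8-isopropyl-1,4-dioxaspiro[4.6]undec-9-en-7-yl]oxy}dimethylsilane
Conditions: TBSCl, imidazole, DMF, 40 °C
Reagents that add atoms: tert-butyldimethylsilyl chloride, CC(C)(C)[Si](C)(C)Cl
Why: Standard silylation of a secondary alcohol. The TBS ether survives steps 5–9, is bulky enough to shield the β face in steps 6 and 7, and is a poor leaving group for β-elimination under mild base.

Step 5
Reactants: 8 TBS ether of 7
Product: 10 (5R,6R)-6-(tert-butyldimethylsilyloxy)-5-isopropylcyclohept-2-en-1-one, via β,γ-unsaturated ketone 9 (not isolated)
Conditions: PPTS, acetone–H2O (10:1), 55 °C; then DBU (0.2 equiv), CH2Cl2, rt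
Reagents that add atoms: water, O
Why: Mild acid hydrolysis of the dioxolane leaves the silyl ether and gives the β,γ-unsaturated ketone 9; amine base then moves the alkene into conjugation through the dienolate. The conjugated isomer 10 is the favoured one and recovered unconjugated material is resubmitted.

Step 6
Reactants: 10 (5R,6R)-6-(tert-butyldimethylsilyloxy)-5-isopropylcyclohept-2-en-1-one; 11 ethyl buta-2,3-dienoate
Product: 13 ethyl 8β-(tert-butyldimethylsilyloxy)-10-oxo-14-nor-1αH,5βH-guai-3-en-15-oate (trans-fused), via cis-fused adduct 12 (not isolated)
Conditions: PPh3 (20 mol %), 11 (3 equiv, slow addition), toluene, 90 °C; then DBU (0.5 equiv), rt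
Reagents that add atoms: none
Why: Phosphine-catalysed allenoate–enone [3+2] annulation (Lu annulation); the closest known cases are annulations of 11 with six-membered cyclic enones under PPh3 in hot toluene. PPh3 adds to the central carbon C3 of 11 to give a phosphonium dienolate whose ester-bearing carbon C4 adds to the enone β-carbon C5 of 10 (α-mode, the normal regiochemistry of unsubstituted allenoates with enones). The C10 enolate then closes the five-membered ring by attack of C1 on the vinylphosphonium terminus C2, formally a 5-endo-trig enolate closure and equally the second bond of an asynchronous [3+2] cycloaddition; a proton shift from C4 to C3 and loss of PPh3 leave the alkene at C3=C4. C5 is set by approach of the dipole to the face of 10 anti to the C7 isopropyl and the pseudo-axial C8 silyloxy group, so that the new C5–C4 bond is α and H5 is β. Ring closure is suprafacial and gives the cis-fused 12 (H1 β) first. C1 is α to the C10 ketone, so DBU equilibrates it, and 13, in which both ring-fusion bonds are equatorial on the seven-membered ring, should be the main component at equilibrium; recovered 12 is resubmitted to the base. The step needs α-regioselectivity, anti facial selectivity and a trans-favouring equilibrium; they rest on the polarity of the dipole, on the two β substituents of 10 and on thermodynamics respectively.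

Step 7
Reactants: 13 ethyl 8β-(tert-butyldimethylsilyloxy)-10-oxo-14-nor-1αH,5βH-guai-3-en-15-oate
Product: 14 ethyl 8β-(tert-butyldimethylsilyloxy)-10β-hydroxy-1αH,5βH-guai-3-en-15-oate
Conditions: MeLi, CeCl3, THF, −78 °C; then aq. NH4Cl
Reagents that add atoms: methyllithium, [Li]C
Why: 1,2-Addition of a non-basic organocerium reagent to an enolisable ketone, chemoselective over the conjugated ester at −78 °C. The reagent attacks C10 from the α face, anti to the pseudo-axial 8β-silyloxy group (1,3 to the carbonyl) and the 7β-isopropyl group, which gives the 10β-hydroxy-10α-methyl carbinol.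

Step 8
Reactants: 14 ethyl 8β-(tert-butyldimethylsilyloxy)-10β-hydroxy-1αH,5βH-guai-3-en-15-oate
Product: 15 8β-(tert-butyldimethylsilyloxy)-1αH,5βH-guai-3-ene-10β,15-diol
Conditions: i-Bu2AlH (4 equiv), CH2Cl2, −78 to 0 °C; then aq. potassium sodium tartrate
Reagents that add atoms: none
Why: 1,2-Reduction of an α,β-unsaturated ester to the allylic alcohol by i-Bu2AlH; the tertiary alcohol only consumes one hydride equivalent and the silyl ether is inert.

Step 9
Reactants: 15 8β-(tert-butyldimethylsilyloxy)-1αH,5βH-guai-3-ene-10β,15-diol
Product: 17 8β-(tert-butyldimethylsilyloxy)-1αH,5βH-guai-3-en-10β-ol, via allylic mesylate 16 (not isolated)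
Conditions: MsCl, Et3N, THF, −40 °C; then LiBHEt3, −40 to 0 °C
Reagents that add atoms: none
Why: One-flask sulfonylation and SN2 hydride displacement of a primary allylic sulfonate by LiBHEt3. The hindered tertiary alcohol is not sulfonylated at −40 °C, and attack at the primary carbon keeps the alkene at C3=C4.

Step 10
Reactants: 17 8β-(tert-butyldimethylsilyloxy)-1αH,5βH-guai-3-en-10β-ol
Product: 18 1αH,5βH-guai-3-ene-8β,10β-diol
Conditions: Bu4NF, THF, rt to 50 °C
Reagents that add atoms: none
Why: Fluoride cleavage of the silyl ether; the alkene and the tertiary alcohol are not affected.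

Step 11
Reactants: 18 1αH,5βH-guai-3-ene-8β,10β-diol; 19 3,4-dimethoxybenzoyl chloride
Product: 20 10β-hydroxy-1αH,5βH-guai-3-en-8β-yl 3,4-dimethoxybenzoate
Conditions: Et3N, DMAP, CH2Cl2, 0 °C to rt
Reagents that add atoms: none
Why: DMAP-catalysed acylation, selective for the secondary alcohol because the tertiary C10 hydroxyl is too hindered to be acylated under these conditions.

Step 12
Reactants: 20 10β-hydroxy-1αH,5βH-guai-3-en-8β-yl 3,4-dimethoxybenzoate
Product: 21 3α,4α-epoxy-10β-hydroxy-1αH,5βH-guaian-8β-yl 3,4-dimethoxybenzoate (CNP0304846.1)
Conditions: mCPBA, NaHCO3, CH2Cl2, 0 °C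
Reagents that add atoms: 3-chloroperoxybenzoic acid, O=C(OO)c1cccc(Cl)c1
Why: Prilezhaev epoxidation of the only electron-rich alkene; the arene is deactivated by its ester carbonyl and the buffer keeps the product from acid. The trans fusion locks the cyclopentene as an envelope with C1 bent to the α face, which makes H2β and H5β pseudo-axial; α attack is staggered to these allylic bonds whereas β attack eclipses them (torsional steering, the preference seen on ring D of trans-fused steroidal 16-enes), so the 3α,4α-epoxide should predominate.

## Compound list

1 | furan | c1ccoc1 | starting material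
2 | 1,1,3,3-tetrabromoacetone | O=C(C(Br)Br)C(Br)Br | starting material
3 | 2,4-dibromo-8-oxabicyclo[3.2.1]oct-6-en-3-one (mixture of C2/C4 epimers) | O=C1C(Br)[C@H]2C=C[C@H](O2)C1Br | intermediate
4 | 8-oxabicyclo[3.2.1]oct-6-en-3-one (meso) | O=C1C[C@H]2C=C[C@H](O2)C1 | intermediate
5 | spiro[1,3-dioxolane-2,3'-[8]oxabicyclo[3.2.1]oct[6]ene] (meso) | O1CCOC12C[C@H]3C=C[C@H](O3)C2 | intermediate
6 | diisopropylzinc | CC(C)[Zn]C(C)C | starting material
7 | (7R,8S)-8-isopropyl-1,4-dioxaspiro[4.6]undec-9-en-7-ol | O[C@@H]2CC3(OCCO3)CC=C[C@@H]2C(C)C | intermediate
8 | tert-butyl{[(7R,8S)-8-isopropyl-1,4-dioxaspiro[4.6]undec-9-en-7-yl]oxy}dimethylsilane | CC(C)(C)[Si](C)(C)O[C@@H]2CC3(OCCO3)CC=C[C@@H]2C(C)C | intermediate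
9 | (5S,6R)-6-(tert-butyldimethylsilyloxy)-5-isopropylcyclohept-3-en-1-one | CC(C)(C)[Si](C)(C)O[C@@H]2CC(=O)CC=C[C@@H]2C(C)C | intermediate
10 | (5R,6R)-6-(tert-butyldimethylsilyloxy)-5-isopropylcyclohept-2-en-1-one | CC(C)(C)[Si](C)(C)O[C@@H]2CC(=O)C=CC[C@@H]2C(C)C | intermediate
11 | ethyl buta-2,3-dienoate | C=C=CC(=O)OCC | starting material
12 | ethyl 8β-(tert-butyldimethylsilyloxy)-10-oxo-14-nor-1βH,5βH-guai-3-en-15-oate (cis-fused) | CC(C)(C)[Si](C)(C)O[C@@H]2CC(=O)[C@H]3CC=C(C(=O)OCC)[C@H]3C[C@@H]2C(C)C | intermediate
13 | ethyl 8β-(tert-butyldimethylsilyloxy)-10-oxo-14-nor-1αH,5βH-guai-3-en-15-oate (trans-fused) | CC(C)(C)[Si](C)(C)O[C@@H]2CC(=O)[C@@H]3CC=C(C(=O)OCC)[C@H]3C[C@@H]2C(C)C | intermediate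
14 | ethyl 8β-(tert-butyldimethylsilyloxy)-10β-hydroxy-1αH,5βH-guai-3-en-15-oate | CC(C)(C)[Si](C)(C)O[C@@H]2C[C@](C)(O)[C@@H]3CC=C(C(=O)OCC)[C@H]3C[C@@H]2C(C)C | intermediate
15 | 8β-(tert-butyldimethylsilyloxy)-1αH,5βH-guai-3-ene-10β,15-diol | CC(C)(C)[Si](C)(C)O[C@@H]2C[C@](C)(O)[C@@H]3CC=C(CO)[C@H]3C[C@@H]2C(C)C | intermediate
16 | 8β-(tert-butyldimethylsilyloxy)-10β-hydroxy-1αH,5βH-guai-3-en-15-yl methanesulfonate | CC(C)(C)[Si](C)(C)O[C@@H]2C[C@](C)(O)[C@@H]3CC=C(COS(C)(=O)=O)[C@H]3C[C@@H]2C(C)C | intermediate
17 | 8β-(tert-butyldimethylsilyloxy)-1αH,5βH-guai-3-en-10β-ol | CC(C)(C)[Si](C)(C)O[C@@H]2C[C@](C)(O)[C@@H]3CC=C(C)[C@H]3C[C@@H]2C(C)C | intermediate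
18 | 1αH,5βH-guai-3-ene-8β,10β-diol | O[C@@H]2C[C@](C)(O)[C@@H]3CC=C(C)[C@H]3C[C@@H]2C(C)C | intermediate
19 | 3,4-dimethoxybenzoyl chloride | COc1ccc(C(=O)Cl)cc1OC | starting material
20 | 10β-hydroxy-1αH,5βH-guai-3-en-8β-yl 3,4-dimethoxybenzoate | COc1ccc(C(=O)O[C@@H]2C[C@](C)(O)[C@@H]3CC=C(C)[C@H]3C[C@@H]2C(C)C)cc1OC | intermediate
21 | 3α,4α-epoxy-10β-hydroxy-1αH,5βH-guaian-8β-yl 3,4-dimethoxybenzoate, (1R,3R,4S,5S,7R,8R,10S) | COc1ccc(C(=O)O[C@@H]2C[C@](C)(O)[C@@H]3C[C@H]4O[C@@]4(C)[C@H]3C[C@@H]2C(C)C)cc1OC | target

## Step count and least certain steps

Total: 12 steps. Longest linear sequence: 12 steps (1 and 2 to 21); the route is linear.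

**Step 6 (key step).** Michael addition of the phosphonium dienolate to a β-alkyl cycloheptenone may be slow, so that oligomerisation of 11 uses up the dipole. Some γ-mode addition, incomplete anti facial selectivity, a C1 equilibrium that does not lie far on the trans side, or base-induced loss of the silyloxy group would each cut the return further.
Fallback: from 10, copper-catalysed conjugate addition of isopropenylmagnesium bromide (CuBr·SMe2 cat., THF, −78 °C) anti to the β substituents and trapping of the enolate with allyl iodide gives the 2,3-trans 2-allyl-3-isopropenyl ketone F1. Ring-closing metathesis with the second-generation Grubbs catalyst closes C3=C4 and gives the trans-fused 14-nor-guai-3-en-10-one F2, with C15 already a methyl group. Organocerium methylation as in step 7 then comes back to the route at 17. This gives up the annulation (C4–C5 and C1–C2 form as two ionic events and C3=C4 by metathesis), uses only standard reactions and bypasses steps 7–9.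

**Step 3.** β-Hydride elimination from the isopropylpalladium species would lead to reductive opening or to transfer of an isomerised alkyl group. Carbopalladation of the less strained [3.2.1] alkene may be slow, and enantioselectivity on a substrate without flanking substituents may be low.
Fallback: from 5, isopropyllithium (Et2O, 0 °C to rt) opens the bridge by syn SN2' attack on the exo face and gives the racemic cis alcohol F3. Lipase-catalysed acylation with vinyl acetate (kinetic resolution; the empirical rule for secondary alcohols predicts acylation of the 7R enantiomer) gives the acetate F4, and methanolysis (K2CO3, MeOH) comes back at 7. Half of the material is lost.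

**Step 5.** Conjugation may stop short, since seven-membered enones keep a sizeable share of the β,γ-isomer at equilibrium, and the base may cause E1cB loss of the silyloxy group.
Fallback: from 8, hydrogenation (H2, Pd/C) gives the saturated ketal F5 and hydrolysis (PPTS, wet acetone) the saturated ketone F6. Kinetic enolisation away from the silyloxy-bearing side (LiN(i-Pr)2, Me3SiCl, THF, −78 °C) gives the trimethylsilyl enol ether F7, and Saegusa–Ito oxidation (Pd(OAc)2, MeCN) comes back at 10. The enone is then formed under kinetic control, with no equilibrium.

**Step 12.** Facial selectivity may be poor or reversed, because steric differences between the two faces are small and the case rests on a torsional effect. Acid-induced opening of the epoxide by the tertiary alcohol is a second hazard.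
Fallback: from 20, N-bromosuccinimide in aqueous THF forms the bromonium ion on the face the peracid preferred (β in this scenario) and water opens it at C4 from the α face to give the 3β-bromo-4α-hydroxy compound F8. DBU closes it with inversion at C3 and comes back at 21. The two-step sequence delivers the epoxide on the face opposite to the one the electrophile attacks.

**Step 7.** Attack from the β face would give the wrong C10 epimer. Competing addition to the ester, and enolisation toward C9 with loss of the silyloxy group, are the other hazards.
Fallback: from 13, Takai–Lombardo methylenation (Zn, CH2Br2, TiCl4) gives the 10(14)-methylene compound F9. Peracid epoxidation of this electron-rich alkene from the same open β face (the enoate alkene is inert) gives the 10β,14-epoxide F10. LiAlH4 (Et2O, 0 °C) opens the epoxide at the methylene carbon and reduces the ester, and the sequence comes back at 15. Oxygen is then delivered from the face that methyl would have taken.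

## Further compounds

F1 | step 6 | 2,3-trans-2-allyl-6-(tert-butyldimethylsilyloxy)-3-isopropenyl-5-isopropylcycloheptan-1-one (3,5-trans, 5,6-cis) | CC(C)(C)[Si](C)(C)O[C@@H]2CC(=O)[C@H](CC=C)[C@@H](C(C)=C)C[C@@H]2C(C)C
F2 | step 6 | 8β-(tert-butyldimethylsilyloxy)-14-nor-1αH,5βH-guai-3-en-10-one | CC(C)(C)[Si](C)(C)O[C@@H]2CC(=O)[C@@H]3CC=C(C)[C@H]3C[C@@H]2C(C)C
F3 | step 3 | rac-cis-8-isopropyl-1,4-dioxaspiro[4.6]undec-9-en-7-ol (racemate, one enantiomer drawn) | O[C@@H]2CC3(OCCO3)CC=C[C@@H]2C(C)C
F4 | step 3 | (7R,8S)-8-isopropyl-1,4-dioxaspiro[4.6]undec-9-en-7-yl acetate | CC(=O)O[C@@H]2CC3(OCCO3)CC=C[C@@H]2C(C)C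
F5 | step 5 | (7R,8R)-7-(tert-butyldimethylsilyloxy)-8-isopropyl-1,4-dioxaspiro[4.6]undecane | CC(C)(C)[Si](C)(C)O[C@@H]2CC3(OCCO3)CCC[C@@H]2C(C)C
F6 | step 5 | (3R,4R)-3-(tert-butyldimethylsilyloxy)-4-isopropylcycloheptan-1-one | CC(C)(C)[Si](C)(C)O[C@@H]2CC(=O)CCC[C@@H]2C(C)C
F7 | step 5 | (5R,6R)-6-(tert-butyldimethylsilyloxy)-5-isopropyl-1-(trimethylsilyloxy)cyclohept-1-ene | CC(C)(C)[Si](C)(C)O[C@@H]2CC(O[Si](C)(C)C)=CCC[C@@H]2C(C)C
F8 | step 12 | 3β-bromo-4α,10β-dihydroxy-1αH,5βH-guaian-8β-yl 3,4-dimethoxybenzoate | COc1ccc(C(=O)O[C@@H]2C[C@](C)(O)[C@@H]3C[C@H](Br)[C@@](C)(O)[C@H]3C[C@@H]2C(C)C)cc1OC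
F9 | step 7 | ethyl 8β-(tert-butyldimethylsilyloxy)-1αH,5βH-guaia-3,10(14)-dien-15-oate | CC(C)(C)[Si](C)(C)O[C@@H]2CC(=C)[C@@H]3CC=C(C(=O)OCC)[C@H]3C[C@@H]2C(C)C
F10 | step 7 | ethyl 8β-(tert-butyldimethylsilyloxy)-10β,14-epoxy-1αH,5βH-guai-3-en-15-oate | CC(C)(C)[Si](C)(C)O[C@@H]2C[C@@]4(CO4)[C@@H]3CC=C(C(=O)OCC)[C@H]3C[C@@H]2C(C)C
A1 | alternative 1 | 1-diazo-4-(5-isopropyl-4-methoxy-2-methylphenyl)butan-2-one | [N-]=[N+]=CC(=O)CCc1cc(C(C)C)c(OC)cc1C
A2 | alternative 1 | 7-isopropyl-6-methoxy-4-methyl-3,8a-dihydroazulen-1(2H)-one (8a-H as H5β) | O=C1CCC2=C(C)C=C(OC)C(C(C)C)=C[C@H]12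
A3 | alternative 2 | (1(10)E)-4,5-epoxygermacr-1(10)-en-8-yl 3,4-dimethoxybenzoate | COc1ccc(C(=O)O[C@@H]2C/C(C)=C/CC[C@]3(C)O[C@H]3C[C@@H]2C(C)C)cc1OC
A4 | alternative 2 | 4β,10β-dihydroxy-1αH,5βH-guaian-8β-yl 3,4-dimethoxybenzoate | COc1ccc(C(=O)O[C@@H]2C[C@](C)(O)[C@@H]3CC[C@](C)(O)[C@H]3C[C@@H]2C(C)C)cc1OC
A5 | alternative 3 | 3-(tert-butyldimethylsilyloxy)-4-isopropyl-5-(trans-5-methyl-4-oxocyclopent-2-en-1-yl)pentanal | CC(C)(C)[Si](C)(C)O[C@H](CC=O)[C@@H](C(C)C)C[C@H]1C=CC(=O)[C@@H]1C
A6 | alternative 3 | 8β-(tert-butyldimethylsilyloxy)-14-nor-1αH,4αH,5βH-guaiane-3,10-dione | CC(C)(C)[Si](C)(C)O[C@@H]2CC(=O)[C@@H]3CC(=O)[C@H](C)[C@H]3C[C@@H]2C(C)C
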